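**Plan**

1. The last bond cut is C2–C3 of the cis-2,3-dihydrobenzofuran (ring O1–C2–C3–C3a–C7a). C2 carries the ring oxygen and the guaiacyl ring, so in the open form it is an ArO–CH2–Ar' carbon whose C–H bonds are activated from both sides and lie 1,5 to a carbenoid carbon on C3a.
2. The oxolane (O1, C2 benzyl, C3 OH, C4 CH2OH, C5 aryl) is then cut at O1–C5, at C4–C5 (aldol to 5-bromovanillin) and at C3–C4 (acetate aldol), back to methyl (S)-glycidate and an aryl Grignard reagent.
3. Forward: the chain is joined C2, then C3–C4, then C4–C5; acid closes the oxolane first; the aryl bromide becomes the aryldiazoacetate; rhodium carbenoid C–H insertion closes the dihydrofuran ring last; reduction and deprotection follow.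
4. Stereochemistry: oxolane C2 from (S)-glycidate, C3 by Cram-chelate Mukaiyama aldol, C4 by anti-selective dianion aldol, C5 by thermodynamically controlled cationic ring closure, benzofuran C2 and C3 by Rh2(S-PTTL)4.

Key step: step 15

Assumption: Rh2(S-PTTL)4 is taken to give the (2R,3S)-cis ester, the sense known for simple 2-(benzyloxy)phenyl diazoacetates; if the sense were opposite, Rh2(R-PTTL)4 would replace it with nothing else changed.
Remark: 13, 14 and 15 are carried as both epimers at the ArCH(OH) carbon (left undefined in their SMILES); this centre is ionised in step 9, so both converge.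
Remark: as a parent ring the oxolane is numbered from the benzyl-bearing carbon (C2) to the aryl-bearing carbon (C5); as an oxolan-2-yl substituent the locants run the other way. The silyl ethers change the CIP descriptor of the CH2O-bearing carbon from S to R with no change in space.

**Route**

Step 1
Reactants: 1 4-bromo-2-methoxyphenol
Product: 2 1-(benzyloxy)-4-bromo-2-methoxybenzene
Conditions: BnBr (1.1 equiv), K2CO3, DMF, rt
Reagents that add atoms: benzyl bromide, BrCc1ccccc1
Why: Williamson etherification of the phenoxide with a benzylic bromide is reliable and masks the phenol for the organomagnesium chemistry that follows.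

Step 2
Reactants: 2 1-(benzyloxy)-4-bromo-2-methoxybenzene; 3 methyl (2S)-oxirane-2-carboxylate (methyl (S)-glycidate)
Product: 5 methyl (2S)-3-[4-(benzyloxy)-3-methoxyphenyl]-2-hydroxypropanoate, via aryl Grignard reagent 4 (not isolated)
Conditions: Mg, THF, 45 °C; then CuBr·SMe2 (10 mol %), 3, THF, −40 → −20 °C; aq. NH4Cl
Reagents that add atoms: none
Why: Copper-catalysed SN2 opening of the epoxide by the aryl Grignard reagent occurs at the unsubstituted CH2 carbon faster than addition to the ester at low temperature, so the glycidate stereocentre is untouched and becomes the (S)-carbinol.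

Step 3
Reactants: 5 hydroxy ester from step 2
Product: 6 methyl (2S)-3-[4-(benzyloxy)-3-methoxyphenyl]-2-(methoxymethoxy)propanoate
Conditions: MOMCl, i-Pr2NEt, CH2Cl2, 0 °C → rt
Reagents that add atoms: chloromethyl methyl ether, COCCl
Why: Acetal protection by O-alkylation with an α-chloro ether under a hindered amine base does not enolise the α-hydroxy ester and installs an ether oxygen that can chelate in step 5.

Step 4
Reactants: 6 methoxymethyl-protected ester from step 3
Product: 7 (2S)-3-[4-(benzyloxy)-3-methoxyphenyl]-2-(methoxymethoxy)propanal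
Conditions: i-Bu2AlH (1.1 equiv), CH2Cl2, −78 °C; aq. potassium sodium tartrate; used crude
Reagents that add atoms: none
Why: Partial hydride reduction of an α-alkoxy ester stops at the chelated aluminium hemiacetal at −78 °C, and using the aldehyde without chromatography keeps its α-centre from epimerising.

Step 5
Reactants: 7 aldehyde from step 4; 8 tert-butyl[(1-methoxyethenyl)oxy]dimethylsilane (silyl ketene acetal of methyl acetate)
Product: 9 methyl (3S,4S)-5-[4-(benzyloxy)-3-methoxyphenyl]-3-hydroxy-4-(methoxymethoxy)pentanoate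
Conditions: MgBr2·OEt2 (3 equiv), CH2Cl2, −78 → −30 °C; 1 M HCl work-up
Reagents that add atoms: none
Why: Mukaiyama aldol addition under Cram-chelate control, in which MgBr2 bridges the aldehyde oxygen and the α-acetal oxygen and the silyl ketene acetal attacks the face opposite the arylmethyl group, should give the 3,4-syn (3S) alcohol.

Step 6
Reactants: 10 3-bromo-4-hydroxy-5-methoxybenzaldehyde (5-bromovanillin)
Product: 11 3-bromo-5-methoxy-4-(methoxymethoxy)benzaldehyde
Conditions: MOMCl, i-Pr2NEt, CH2Cl2, 0 °C → rt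
Reagents that add atoms: chloromethyl methyl ether, COCCl
Why: Acetal protection of the acidic phenol keeps the aldehyde electrophilic towards the enolate of step 7 and gives a group that the acid of step 9 removes.

Step 7
Reactants: 9 β-hydroxy ester from step 5; 11 protected bromovanillin from step 6
Product: 13 methyl (2R,3S,4S)-5-[4-(benzyloxy)-3-methoxyphenyl]-2-{[3-bromo-5-methoxy-4-(methoxymethoxy)phenyl](hydroxy)methyl}-3-hydroxy-4-(methoxymethoxy)pentanoate (both carbinol epimers), via dilithium dianion 12 (not isolated)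
Conditions: LiN(i-Pr)2 (2.3 equiv), THF, −78 → −30 °C; then 11 (1.5 equiv), −78 °C; aq. NH4Cl at −78 °C
Reagents that add atoms: none
Why: Fráter–Seebach-type aldol addition, in which the lithium alkoxide–enolate forms a six-membered chelate whose face anti to the C4 side chain is open, should add the aldehyde at C2 anti to the C3 oxygen (2R), while the configuration of the new benzylic carbinol does not matter because it is ionised in step 9.

Step 8
Reactants: 13 aldol adduct from step 7
Product: 14 (2R,3S,4S)-5-[4-(benzyloxy)-3-methoxyphenyl]-2-{[3-bromo-5-methoxy-4-(methoxymethoxy)phenyl](hydroxy)methyl}-4-(methoxymethoxy)pentane-1,3-diol (both carbinol epimers)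
Conditions: LiBH4 (3 equiv), THF–MeOH, 0 °C → rt
Reagents that add atoms: none
Why: Borohydride reduction of a β-hydroxy methyl ester to the primary alcohol is hydroxyl-assisted and fast, and leaves the aryl bromide, the acetals and the benzyl ether intact.

Step 9
Reactants: 14 triol from step 8
Product: 16 (2S,3S,4S,5S)-2-[4-(benzyloxy)-3-methoxybenzyl]-5-(3-bromo-4-hydroxy-5-methoxyphenyl)-4-(hydroxymethyl)oxolan-3-ol, via phenolic tetraol 15 (not isolated)
Conditions: conc. HCl (5 equiv), MeOH, 45 °C; evaporate; then TsOH·H2O (5 mol %), CH2Cl2, rt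
Reagents that add atoms: none
Why: Acidic methanolysis removes both methoxymethyl groups and the freed p-hydroxybenzylic alcohol ionises to a quinone-methide-like cation that only the hydroxyl at pentane C4 can trap in a five-membered ring (the others would give oxetanes), an SN1 cycloetherification in which reversible ionisation should let the aryl group settle trans to the neighbouring CH2OH group (5S).

Step 10
Reactants: 17 [4-(benzyloxy)-3-methoxyphenyl]methanol
Product: 18 1-(benzyloxy)-4-(chloromethyl)-2-methoxybenzene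
Conditions: SOCl2 (1.2 equiv), CH2Cl2, 0 °C; evaporate; used at once
Reagents that add atoms: thionyl chloride, ClS(Cl)=O
Why: Chlorodehydroxylation of an electron-rich benzylic alcohol through its chlorosulfite is rapid, and the labile chloride is used without storage.

Step 11
Reactants: 16 oxolane phenol from step 9; 18 benzylic chloride from step 10
Product: 19 (2S,3S,4S,5S)-2-[4-(benzyloxy)-3-methoxybenzyl]-5-(4-{[4-(benzyloxy)-3-methoxybenzyl]oxy}-3-bromo-5-methoxyphenyl)-4-(hydroxymethyl)oxolan-3-ol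
Conditions: K2CO3 (2 equiv), KI (10 mol %), DMF, rt
Reagents that add atoms: none
Why: Williamson etherification is chemoselective because carbonate deprotonates only the phenol and not the two alcohols, and it installs the ArO–CH2–Ar' unit whose C–H bond is used in step 15.

Step 12
Reactants: 19 diol from step 11
Product: 20 (2S,3S,4R,5S)-2-[4-(benzyloxy)-3-methoxybenzyl]-5-(4-{[4-(benzyloxy)-3-methoxybenzyl]oxy}-3-bromo-5-methoxyphenyl)-3-[(tert-butyldimethylsilyl)oxy]-4-{[(tert-butyldimethylsilyl)oxy]methyl}oxolane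
Conditions: TBSOTf (2.5 equiv), 2,6-lutidine (4 equiv), CH2Cl2, 0 °C
Reagents that add atoms: tert-butyldimethylsilyl trifluoromethanesulfonate, CC(C)(C)[Si](C)(C)OS(=O)(=O)C(F)(F)F
Why: Silylation with a silyl triflate covers the primary and the hindered secondary hydroxyl, which would otherwise undergo O–H insertion with the carbenoid.

Step 13
Reactants: 20 bis-silyl aryl bromide from step 12; 21 methyl bromoacetate
Product: 23 methyl 2-[2-{[4-(benzyloxy)-3-methoxybenzyl]oxy}-5-[(2S,3R,4S,5S)-5-[4-(benzyloxy)-3-methoxybenzyl]-4-[(tert-butyldimethylsilyl)oxy]-3-{[(tert-butyldimethylsilyl)oxy]methyl}oxolan-2-yl]-3-methoxyphenyl]acetate, via Reformatsky reagent 22 (not isolated)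
Conditions: Zn dust (Me3SiCl-activated), 21, THF, 40 °C; then 20, Pd(dba)2 (5 mol %), XPhos (10 mol %), THF, 60 °C
Reagents that add atoms: none
Why: Negishi-type α-arylation, in which the zinc ester enolate transmetalates to the arylpalladium bromide formed by oxidative addition to zerovalent palladium and reductive elimination gives the arylacetate, needs no strong base that could touch the silyl or benzyl ethers.

Step 14
Reactants: 23 methyl arylacetate from step 13
Product: 24 methyl 2-[2-{[4-(benzyloxy)-3-methoxybenzyl]oxy}-5-[(2S,3R,4S,5S)-5-[4-(benzyloxy)-3-methoxybenzyl]-4-[(tert-butyldimethylsilyl)oxy]-3-{[(tert-butyldimethylsilyl)oxy]methyl}oxolan-2-yl]-3-methoxyphenyl]-2-diazoacetate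
Conditions: p-ABSA (1.5 equiv), DBU (2 equiv), MeCN, 0 °C → rt
Reagents that add atoms: 4-acetamidobenzenesulfonyl azide, CC(=O)Nc1ccc(cc1)S(=O)(=O)N=[N+]=[N-]
Why: Regitz diazo transfer from a sulfonyl azide to the DBU-generated arylacetate enolate is the standard entry to aryldiazoacetates and tolerates ortho-alkoxy groups.

Step 15
Reactants: 24 aryldiazoacetate from step 14
Product: 25 methyl (2R,3S)-2-[4-(benzyloxy)-3-methoxyphenyl]-5-[(2S,3R,4S,5S)-5-[4-(benzyloxy)-3-methoxybenzyl]-4-[(tert-butyldimethylsilyl)oxy]-3-{[(tert-butyldimethylsilyl)oxy]methyl}oxolan-2-yl]-7-methoxy-2,3-dihydro-1-benzofuran-3-carboxylate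
Conditions: Rh2(S-PTTL)4 (2 mol %), toluene, −60 °C, slow addition of 24
Reagents that add atoms: none
Why: Rh2(S-PTTL)4 expels N2 from 24 to give a donor/acceptor rhodium carbenoid, which inserts into one C–H bond of the neighbouring ArO–CH2–Ar' group through a concerted, asynchronous three-centre transition state with hydride-transfer character. The closest known reaction type is the cis- and enantioselective intramolecular C–H insertion of methyl 2-(2-benzyloxyphenyl)-2-diazoacetates catalysed by chiral dirhodium tetrakis(N-phthaloylamino acid carboxylates). The dihydrofuran ring closes as a five-membered ring by 1,5-insertion (carbenoid carbon, C3a, C7a, O1, C2), which forms the C2–C3 bond. Both new stereocentres are catalyst-controlled: the phthalimido walls of the S-ligand select which diastereotopic benzylic hydrogen is engaged (C2, R) and which carbenoid face reacts (C3, S), and they hold the aryl group on the side of the ester so that the kinetic cis isomer should result. Site selectivity rests on the substrate, because the only C–H bond that is both 1,5 to the carbenoid carbon and activated by an ether oxygen together with the electron-rich 4-benzyloxy-3-methoxyphenyl ring is the one that reacts, while the oxolane and silyl ether C–H bonds sit at the far meta position and cannot reach. Low temperature, toluene and the absence of base keep the epimerisable cis ester intact, and the catalyst is expected to dominate the oxolane stereocentres because they lie six bonds from the reacting carbon.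

Step 16
Reactants: 25 cis ester from step 15
Product: 26 [(2R,3R)-2-[4-(benzyloxy)-3-methoxyphenyl]-5-[(2S,3R,4S,5S)-5-[4-(benzyloxy)-3-methoxybenzyl]-4-[(tert-butyldimethylsilyl)oxy]-3-{[(tert-butyldimethylsilyl)oxy]methyl}oxolan-2-yl]-7-methoxy-2,3-dihydro-1-benzofuran-3-yl]methanol
Conditions: i-Bu2AlH (4 equiv), CH2Cl2, −78 → −40 °C; aq. potassium sodium tartrate
Reagents that add atoms: none
Why: Hydride reduction of the ester by i-Bu2AlH in a non-basic, non-polar medium proceeds through aluminium acetals at low temperature, so the cis C3 centre should not epimerise before it becomes a non-enolisable CH2OH carbon.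

Step 17
Reactants: 26 bis-silyl alcohol from step 16
Product: 27 (2S,3S,4S,5S)-2-[4-(benzyloxy)-3-methoxybenzyl]-5-[(2R,3R)-2-[4-(benzyloxy)-3-methoxyphenyl]-3-(hydroxymethyl)-7-methoxy-2,3-dihydro-1-benzofuran-5-yl]-4-(hydroxymethyl)oxolan-3-ol
Conditions: n-Bu4NF (3 equiv), THF, 0 °C → rt
Reagents that add atoms: none
Why: Fluoride-induced desilylation frees the two oxolane hydroxyls while both phenols are still benzylated, so the basic medium cannot open the benzylic ethers through quinone methides.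

Step 18
Reactants: 27 dibenzyl triol from step 17
Product: 28 (2S,3S,4S,5S)-2-(4-hydroxy-3-methoxybenzyl)-5-[(2R,3R)-2-(4-hydroxy-3-methoxyphenyl)-3-(hydroxymethyl)-7-methoxy-2,3-dihydro-1-benzofuran-5-yl]-4-(hydroxymethyl)oxolan-3-ol (CNP0179668.1)
Conditions: H2 (1 atm), Pd/C (10 wt %), EtOAc–EtOH, rt, stopped at full conversion
Reagents that add atoms: none
Why: Hydrogenolysis of the two phenolic benzyl ethers over Pd/C is much faster than cleavage of the cyclic benzylic C–O bonds and runs under neutral conditions, avoiding the acid or base that could epimerise the 2-(4-hydroxyaryl) rings through quinone methides.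

**Compound list**

1 | 4-bromo-2-methoxyphenol | COc1cc(Br)ccc1O | starting material
2 | 1-(benzyloxy)-4-bromo-2-methoxybenzene | COc1cc(Br)ccc1OCc1ccccc1 | intermediate
3 | methyl (2S)-oxirane-2-carboxylate | COC(=O)[C@@H]1CO1 | starting material
4 | [4-(benzyloxy)-3-methoxyphenyl]magnesium bromide | COc1cc([Mg]Br)ccc1OCc1ccccc1 | intermediate (not isolated)
5 | methyl (2S)-3-[4-(benzyloxy)-3-methoxyphenyl]-2-hydroxypropanoate | COc1cc(C[C@@H](C(=O)OC)O)ccc1OCc1ccccc1 | intermediate
6 | methyl (2S)-3-[4-(benzyloxy)-3-methoxyphenyl]-2-(methoxymethoxy)propanoate | COc1cc(C[C@@H](C(=O)OC)OCOC)ccc1OCc1ccccc1 | intermediate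
7 | (2S)-3-[4-(benzyloxy)-3-methoxyphenyl]-2-(methoxymethoxy)propanal | COc1cc(C[C@@H](C=O)OCOC)ccc1OCc1ccccc1 | intermediate
8 | tert-butyl[(1-methoxyethenyl)oxy]dimethylsilane | C=C(OC)O[Si](C)(C)C(C)(C)C | starting material
9 | methyl (3S,4S)-5-[4-(benzyloxy)-3-methoxyphenyl]-3-hydroxy-4-(methoxymethoxy)pentanoate | COc1cc(C[C@@H]([C@@H](O)CC(=O)OC)OCOC)ccc1OCc1ccccc1 | intermediate
10 | 3-bromo-4-hydroxy-5-methoxybenzaldehyde | COc1cc(C=O)cc(Br)c1O | starting material
11 | 3-bromo-5-methoxy-4-(methoxymethoxy)benzaldehyde | COCOc1c(Br)cc(C=O)cc1OC | intermediate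
12 | dilithium salt of the C3-alkoxide C1-enolate of 9 | [Li+].[Li+].COc1cc(C[C@@H]([C@@H]([O-])C=C([O-])OC)OCOC)ccc1OCc1ccccc1 | intermediate (not isolated)
13 | methyl (2R,3S,4S)-5-[4-(benzyloxy)-3-methoxyphenyl]-2-{[3-bromo-5-methoxy-4-(methoxymethoxy)phenyl](hydroxy)methyl}-3-hydroxy-4-(methoxymethoxy)pentanoate, both carbinol epimers | COc1cc(C[C@@H]([C@@H](O)[C@H](C(=O)OC)C(O)c2cc(Br)c(OCOC)c(OC)c2)OCOC)ccc1OCc1ccccc1 | intermediate
14 | (2R,3S,4S)-5-[4-(benzyloxy)-3-methoxyphenyl]-2-{[3-bromo-5-methoxy-4-(methoxymethoxy)phenyl](hydroxy)methyl}-4-(methoxymethoxy)pentane-1,3-diol, both carbinol epimers | COc1cc(C[C@@H]([C@@H](O)[C@H](CO)C(O)c2cc(Br)c(OCOC)c(OC)c2)OCOC)ccc1OCc1ccccc1 | intermediate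
15 | (2R,3S,4S)-5-[4-(benzyloxy)-3-methoxyphenyl]-2-[(3-bromo-4-hydroxy-5-methoxyphenyl)(hydroxy)methyl]pentane-1,3,4-triol, both carbinol epimers | COc1cc(C[C@@H]([C@@H](O)[C@H](CO)C(O)c2cc(Br)c(O)c(OC)c2)O)ccc1OCc1ccccc1 | intermediate (not isolated)
16 | (2S,3S,4S,5S)-2-[4-(benzyloxy)-3-methoxybenzyl]-5-(3-bromo-4-hydroxy-5-methoxyphenyl)-4-(hydroxymethyl)oxolan-3-ol | COc1cc(C[C@@H]2O[C@H](c3cc(Br)c(O)c(OC)c3)[C@@H](CO)[C@@H]2O)ccc1OCc1ccccc1 | intermediate
17 | [4-(benzyloxy)-3-methoxyphenyl]methanol | COc1cc(CO)ccc1OCc1ccccc1 | starting material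
18 | 1-(benzyloxy)-4-(chloromethyl)-2-methoxybenzene | COc1cc(CCl)ccc1OCc1ccccc1 | intermediate
19 | (2S,3S,4S,5S)-2-[4-(benzyloxy)-3-methoxybenzyl]-5-(4-{[4-(benzyloxy)-3-methoxybenzyl]oxy}-3-bromo-5-methoxyphenyl)-4-(hydroxymethyl)oxolan-3-ol | COc1cc(C[C@@H]2O[C@H](c3cc(Br)c(OCc4ccc(OCc5ccccc5)c(OC)c4)c(OC)c3)[C@@H](CO)[C@@H]2O)ccc1OCc1ccccc1 | intermediate
20 | (2S,3S,4R,5S)-2-[4-(benzyloxy)-3-methoxybenzyl]-5-(4-{[4-(benzyloxy)-3-methoxybenzyl]oxy}-3-bromo-5-methoxyphenyl)-3-[(tert-butyldimethylsilyl)oxy]-4-{[(tert-butyldimethylsilyl)oxy]methyl}oxolane | COc1cc(C[C@@H]2O[C@H](c3cc(Br)c(OCc4ccc(OCc5ccccc5)c(OC)c4)c(OC)c3)[C@@H](CO[Si](C)(C)C(C)(C)C)[C@@H]2O[Si](C)(C)C(C)(C)C)ccc1OCc1ccccc1 | intermediate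
21 | methyl bromoacetate | COC(=O)CBr | starting material
22 | bromo(2-methoxy-2-oxoethyl)zinc | COC(=O)C[Zn]Br | intermediate (not isolated)
23 | methyl 2-[2-{[4-(benzyloxy)-3-methoxybenzyl]oxy}-5-[(2S,3R,4S,5S)-5-[4-(benzyloxy)-3-methoxybenzyl]-4-[(tert-butyldimethylsilyl)oxy]-3-{[(tert-butyldimethylsilyl)oxy]methyl}oxolan-2-yl]-3-methoxyphenyl]acetate | COc1cc(C[C@@H]2O[C@H](c3cc(OC)c(OCc4ccc(OCc5ccccc5)c(OC)c4)c(c3)CC(=O)OC)[C@@H](CO[Si](C)(C)C(C)(C)C)[C@@H]2O[Si](C)(C)C(C)(C)C)ccc1OCc1ccccc1 | intermediate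
24 | methyl 2-[2-{[4-(benzyloxy)-3-methoxybenzyl]oxy}-5-[(2S,3R,4S,5S)-5-[4-(benzyloxy)-3-methoxybenzyl]-4-[(tert-butyldimethylsilyl)oxy]-3-{[(tert-butyldimethylsilyl)oxy]methyl}oxolan-2-yl]-3-methoxyphenyl]-2-diazoacetate | COc1cc(C[C@@H]2O[C@H](c3cc(OC)c(OCc4ccc(OCc5ccccc5)c(OC)c4)c(c3)C(=[N+]=[N-])C(=O)OC)[C@@H](CO[Si](C)(C)C(C)(C)C)[C@@H]2O[Si](C)(C)C(C)(C)C)ccc1OCc1ccccc1 | intermediate
25 | methyl (2R,3S)-2-[4-(benzyloxy)-3-methoxyphenyl]-5-[(2S,3R,4S,5S)-5-[4-(benzyloxy)-3-methoxybenzyl]-4-[(tert-butyldimethylsilyl)oxy]-3-{[(tert-butyldimethylsilyl)oxy]methyl}oxolan-2-yl]-7-methoxy-2,3-dihydro-1-benzofuran-3-carboxylate | COc1cc(C[C@@H]2O[C@H](c3cc(OC)c4c(c3)[C@H](C(=O)OC)[C@H](c3ccc(OCc5ccccc5)c(OC)c3)O4)[C@@H](CO[Si](C)(C)C(C)(C)C)[C@@H]2O[Si](C)(C)C(C)(C)C)ccc1OCc1ccccc1 | intermediate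
26 | [(2R,3R)-2-[4-(benzyloxy)-3-methoxyphenyl]-5-[(2S,3R,4S,5S)-5-[4-(benzyloxy)-3-methoxybenzyl]-4-[(tert-butyldimethylsilyl)oxy]-3-{[(tert-butyldimethylsilyl)oxy]methyl}oxolan-2-yl]-7-methoxy-2,3-dihydro-1-benzofuran-3-yl]methanol | COc1cc(C[C@@H]2O[C@H](c3cc(OC)c4c(c3)[C@H](CO)[C@H](c3ccc(OCc5ccccc5)c(OC)c3)O4)[C@@H](CO[Si](C)(C)C(C)(C)C)[C@@H]2O[Si](C)(C)C(C)(C)C)ccc1OCc1ccccc1 | intermediate
27 | (2S,3S,4S,5S)-2-[4-(benzyloxy)-3-methoxybenzyl]-5-[(2R,3R)-2-[4-(benzyloxy)-3-methoxyphenyl]-3-(hydroxymethyl)-7-methoxy-2,3-dihydro-1-benzofuran-5-yl]-4-(hydroxymethyl)oxolan-3-ol | COc1cc(C[C@@H]2O[C@H](c3cc(OC)c4c(c3)[C@H](CO)[C@H](c3ccc(OCc5ccccc5)c(OC)c3)O4)[C@@H](CO)[C@@H]2O)ccc1OCc1ccccc1 | intermediate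
28 | (2S,3S,4S,5S)-2-(4-hydroxy-3-methoxybenzyl)-5-[(2R,3R)-2-(4-hydroxy-3-methoxyphenyl)-3-(hydroxymethyl)-7-methoxy-2,3-dihydro-1-benzofuran-5-yl]-4-(hydroxymethyl)oxolan-3-ol | COc1cc(C[C@@H]2O[C@H](c3cc(OC)c4c(c3)[C@H](CO)[C@H](c3ccc(O)c(OC)c3)O4)[C@@H](CO)[C@@H]2O)ccc1O | target

**Count and risks**

Total step count: 18. Longest linear sequence: 16 steps (steps 1–5, 7–9, 11–18).

Steps most likely to fail:

Step 15. The chiral catalyst may not override the bias of the oxolane stereocentres, so that facial selectivity, and with it the cis ratio, erodes. The fallback sets out from 23 and comes back at 26, and adds a substrate-bound control element to the same C–H insertion. Saponification of 23 (LiOH, THF–H2O) gives the arylacetic acid F1. Esterification (DCC, DMAP, CH2Cl2) with (2S)-2-hydroxy-1-(pyrrolidin-1-yl)propan-1-one gives the lactamide ester F2; the R-lactamide would be used if the S one proved mismatched. Diazo transfer (p-ABSA, DBU) gives the diazoester F3. Insertion with Rh2(S-PTTL)4 in toluene at −60 °C under double stereodifferentiation gives the cis-dihydrobenzofuran lactamide ester F4. LiBH4 in THF at 0 °C cleaves the auxiliary reductively and returns alcohol 26.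

Step 9. The formaldehyde unit released from the aliphatic acetal may be captured by the neighbouring hydroxyls as a cyclic formal, or the benzylic cation may fragment with loss of formaldehyde instead of closing the ring. The fallback sets out from 14 and comes back at 16, and closes the ring with every hydroxyl masked. Acetylation of 14 (Ac2O, pyridine, DMAP) gives the triacetate F5. CF3CO2H in CH2Cl2 with MeOH (20 equiv) at 0 °C unmasks the phenol and the chain oxygen; the benzylic acetate leaves through the quinone methide and the ring closes to the oxolane diacetate F6. K2CO3 in MeOH removes the two acetates and returns 16.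

Step 13. Oxidative addition at the electron-rich, ortho-alkoxylated bromide may be slow, and the zinc enolate may be protonated or self-condense, so that reduced arene forms in place of the coupled product. The fallback sets out from 20 and comes back at 24, bypassing 23 and the diazo transfer. Bromine–lithium exchange (n-BuLi, THF, −78 °C) and addition to dimethyl oxalate (3 equiv, −78 °C) gives the aryl glyoxylate F7. Condensation with 4-methylbenzenesulfonohydrazide (MeOH, 50 °C) gives the tosylhydrazone F8. DBU in CH2Cl2 at rt eliminates sulfinate (Bamford–Stevens) and gives 24.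

Further compounds
F1 | step 15 | free arylacetic acid corresponding to methyl ester 23 | COc1cc(C[C@@H]2O[C@H](c3cc(OC)c(OCc4ccc(OCc5ccccc5)c(OC)c4)c(c3)CC(=O)O)[C@@H](CO[Si](C)(C)C(C)(C)C)[C@@H]2O[Si](C)(C)C(C)(C)C)ccc1OCc1ccccc1
F2 | step 15 | (2S)-1-oxo-1-(pyrrolidin-1-yl)propan-2-yl ester of acid F1 | COc1cc(C[C@@H]2O[C@H](c3cc(OC)c(OCc4ccc(OCc5ccccc5)c(OC)c4)c(c3)CC(=O)O[C@@H](C)C(=O)N6CCCC6)[C@@H](CO[Si](C)(C)C(C)(C)C)[C@@H]2O[Si](C)(C)C(C)(C)C)ccc1OCc1ccccc1
F3 | step 15 | (2S)-1-oxo-1-(pyrrolidin-1-yl)propan-2-yl aryldiazoacetate, the lactamide analogue of 24 | COc1cc(C[C@@H]2O[C@H](c3cc(OC)c(OCc4ccc(OCc5ccccc5)c(OC)c4)c(c3)C(=[N+]=[N-])C(=O)O[C@@H](C)C(=O)N6CCCC6)[C@@H](CO[Si](C)(C)C(C)(C)C)[C@@H]2O[Si](C)(C)C(C)(C)C)ccc1OCc1ccccc1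
F4 | step 15 | (2S)-1-oxo-1-(pyrrolidin-1-yl)propan-2-yl (2R,3S)-cis-2,3-dihydrobenzofuran-3-carboxylate, the lactamide analogue of 25 | COc1cc(C[C@@H]2O[C@H](c3cc(OC)c4c(c3)[C@H](C(=O)O[C@@H](C)C(=O)N6CCCC6)[C@H](c3ccc(OCc5ccccc5)c(OC)c3)O4)[C@@H](CO[Si](C)(C)C(C)(C)C)[C@@H]2O[Si](C)(C)C(C)(C)C)ccc1OCc1ccccc1
F5 | step 9 | (2R,3S,4S)-2-{(acetyloxy)[3-bromo-5-methoxy-4-(methoxymethoxy)phenyl]methyl}-5-[4-(benzyloxy)-3-methoxyphenyl]-4-(methoxymethoxy)pentane-1,3-diyl diacetate, both epimers at the benzylic carbon | COc1cc(C[C@@H]([C@@H](OC(C)=O)[C@H](COC(C)=O)C(OC(C)=O)c2cc(Br)c(OCOC)c(OC)c2)OCOC)ccc1OCc1ccccc1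
F6 | step 9 | (2S,3S,4R,5S)-4-[(acetyloxy)methyl]-2-[4-(benzyloxy)-3-methoxybenzyl]-5-(3-bromo-4-hydroxy-5-methoxyphenyl)oxolan-3-yl acetate | COc1cc(C[C@@H]2O[C@H](c3cc(Br)c(O)c(OC)c3)[C@@H](COC(C)=O)[C@@H]2OC(C)=O)ccc1OCc1ccccc1
F7 | step 13 | methyl aryl(oxo)acetate, the 2-oxo analogue of 23 | COc1cc(C[C@@H]2O[C@H](c3cc(OC)c(OCc4ccc(OCc5ccccc5)c(OC)c4)c(c3)C(=O)C(=O)OC)[C@@H](CO[Si](C)(C)C(C)(C)C)[C@@H]2O[Si](C)(C)C(C)(C)C)ccc1OCc1ccccc1
F8 | step 13 | 4-methylbenzenesulfonylhydrazone of keto ester F7 | COc1cc(C[C@@H]2O[C@H](c3cc(OC)c(OCc4ccc(OCc5ccccc5)c(OC)c4)c(c3)C(=NNS(=O)(=O)c6ccc(C)cc6)C(=O)OC)[C@@H](CO[Si](C)(C)C(C)(C)C)[C@@H]2O[Si](C)(C)C(C)(C)C)ccc1OCc1ccccc1
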